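**Plan** (chain numbered C1 = CH2OBz to C10 = exocyclic =CH; lactone ring O1'–C5')
1. Retrosynthesis: both acetates come off last; then the C7–C8 bond is cut. C8 is a carbinol carbon bonded directly to C7, the methyl-bearing sp2 carbon of the (6E)-alkene, so an (E)-alkenyl iodide (12) and an aldehyde (25) can be joined with the bond and the C8 centre made together. The (E)-exocyclic C10=C3' alkene on the γ-butyrolactone ring holds O8 away from the lactone carbonyl.
2. Aldehyde 25: C10=C3' is cut by aldol/dehydration (lactone 18 + 3-silyloxypropanal), the isobutenyl C=C by a Wittig reaction; the lactone ring with C4'/C5' comes from 2-deoxy-D-ribose.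
3. Iodide 12: C3–C4 is cut by a Negishi sp3–sp2 coupling ((Z)-3-iodobut-2-enyl ether + pent-3-ynylzinc); the C7–I bond comes from the alkyne by hydrozirconation/iodination.
4. Forward: the only ring (the lactone) is present from step 8; side chains are added to it (steps 12–14), the C9 chain is built separately (steps 1–7), and the two are joined in step 17, followed by desilylation and double acetylation.
5. Stereochemistry: C4'/C5' from the chiral pool; C8 from the chiral ligand in step 17; 2Z from anti-hydroalumination plus retentive coupling; 6E from syn-hydrozirconation; exocyclic E from the elimination in step 14.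

Key step: step 17

Remarks: 13 is drawn as the open-chain aldehyde, although the commercial sugar is a hemiacetal mixture. The sense of induction of the sulfonamide ligand in step 17 is an assumption (the (S)-ligand is taken to give Si-face attack); both antipodes are available.

**Route**

Step 1
Reactants: 1 pent-3-yn-1-ol
Product: 2 5-iodopent-2-yne
Conditions: I2, PPh3, imidazole, CH2Cl2, 0 °C to rt
Reagents that add atoms: iodine, II
Why: Appel-type iodination, in which the alkoxyphosphonium ion formed from Ph3P/I2 is displaced by iodide in an SN2 step at the primary carbon while the internal alkyne is inert.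

Step 2
Reactants: 3 but-2-yn-1-ol
Product: 5 (Z)-3-iodobut-2-en-1-ol, via cyclic alkenylalanate 4 (not isolated)
Conditions: NaAlH2(OCH2CH2OCH3)2, THF, 0 °C to rt; then I2, THF, −78 to 0 °C
Reagents that add atoms: iodine, II
Why: Hydroxyl-directed anti-hydroalumination of a propargylic alcohol delivers hydride to C2 and aluminium to C3 inside the five-membered alkoxyalanate 4, and iodinolysis of the C–Al bond with retention should give the (Z)-iodide that later becomes the 2Z alkene.

Step 3
Reactants: 5 (Z)-3-iodobut-2-en-1-ol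
Product: 6 (Z)-tert-butyl[(3-iodobut-2-en-1-yl)oxy]dimethylsilane
Conditions: TBSCl, imidazole, CH2Cl2, rt
Reagents that add atoms: tert-butyldimethylsilyl chloride, CC(C)(C)[Si](C)(C)Cl
Why: Standard imidazole-promoted silylation of a primary alcohol, needed because a free hydroxyl would quench the organozinc and zirconium hydride reagents of the next two steps.

Step 4
Reactants: 2 5-iodopent-2-yne; 6 (Z)-tert-butyl[(3-iodobut-2-en-1-yl)oxy]dimethylsilane
Product: 8 (Z)-tert-butyldimethyl[(3-methyloct-2-en-6-yn-1-yl)oxy]silane, via pent-3-ynylzinc iodide 7 (not isolated)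
Conditions: 2, Zn dust, LiCl, THF, 40 °C; then 6, PdCl2(dppf) (3 mol %), THF, rt
Reagents that add atoms: none
Why: Negishi sp3–sp2 coupling, in which zinc inserts into the primary C–I bond of 2 to give 7 and palladium-catalysed coupling with the alkenyl iodide proceeds with retention, so the (Z)-trisubstituted alkene is carried over intact.

Step 5
Reactants: 8 (Z)-tert-butyldimethyl[(3-methyloct-2-en-6-yn-1-yl)oxy]silane
Product: 10 tert-butyl{[(2Z,6E)-7-iodo-3-methylocta-2,6-dien-1-yl]oxy}dimethylsilane, via alkenylzirconocene chloride 9 (not isolated)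
Conditions: Cp2Zr(H)Cl (2.5 equiv), THF, 50 °C; then I2, THF, 0 °C
Reagents that add atoms: iodine, II
Why: Syn-hydrozirconation of the methyl-capped internal alkyne under equilibrating conditions (excess hydride, warming) should settle zirconium on the less hindered methyl-bearing carbon, and iodinolysis with retention then gives the (E)-2-iodoalkene, while the trisubstituted alkene and the silyl ether do not react.

Step 6
Reactants: 10 tert-butyl{[(2Z,6E)-7-iodo-3-methylocta-2,6-dien-1-yl]oxy}dimethylsilane
Product: 11 (2Z,6E)-7-iodo-3-methylocta-2,6-dien-1-ol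
Conditions: camphorsulfonic acid (10 mol %), MeOH, 0 °C to rt
Reagents that add atoms: none
Why: Acid-catalysed methanolysis of a primary allylic silyl ether, which leaves the alkenyl iodide and both alkene geometries untouched.

Step 7
Reactants: 11 (2Z,6E)-7-iodo-3-methylocta-2,6-dien-1-ol
Product: 12 (2Z,6E)-7-iodo-3-methylocta-2,6-dien-1-yl benzoate
Conditions: BzCl, pyridine, DMAP (cat.), CH2Cl2, 0 °C
Reagents that add atoms: benzoyl chloride, O=C(Cl)c1ccccc1
Why: Nucleophile-catalysed acylation of the primary allylic alcohol, placing the benzoate only after the hydride and organozinc steps that an ester would not survive.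

Step 8
Reactants: 13 2-deoxy-D-ribose
Product: 14 2-deoxy-D-ribono-1,4-lactone [(4S,5R)-4-hydroxy-5-(hydroxymethyl)oxolan-2-one]
Conditions: Br2, H2O, rt, dark; neutralisation on work-up
Reagents that add atoms: none
Why: Bromine-water oxidation of an aldose hemiacetal to the aldono-1,4-lactone, in which C3 and C4 of the sugar become the (4S) and (5R) centres of the lactone without being touched.

Step 9
Reactants: 14 2-deoxy-D-ribono-1,4-lactone
Product: 15 (4S,5R)-4-[(tert-butyldimethylsilyl)oxy]-5-{[(tert-butyldimethylsilyl)oxy]methyl}oxolan-2-one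
Conditions: TBSCl (2.5 equiv), imidazole, DMF, rt
Reagents that add atoms: tert-butyldimethylsilyl chloride, CC(C)(C)[Si](C)(C)Cl
Why: Exhaustive imidazole-promoted silylation of both hydroxyls.

Step 10
Reactants: 15 the bis-silyl ether
Product: 16 (4S,5R)-4-[(tert-butyldimethylsilyl)oxy]-5-(hydroxymethyl)oxolan-2-one
Conditions: CF3CO2H/H2O/THF (1:1:4), 0 °C
Reagents that add atoms: none
Why: Acid-mediated hydrolysis is much faster at the unhindered primary silyl ether than at the secondary one on the ring, so the hydroxymethyl group should be freed selectively.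

Step 11
Reactants: 16 the primary alcohol
Product: 17 (2S,3S)-3-[(tert-butyldimethylsilyl)oxy]-5-oxooxolane-2-carbaldehyde
Conditions: Dess–Martin periodinane (DMP), CH2Cl2, 0 °C to rt; crude aldehyde used at once
Reagents that add atoms: none
Why: Dess–Martin oxidation of the primary alcohol under non-basic conditions, chosen so that the α-oxygenated aldehyde is neither epimerised nor over-oxidised.

Step 12
Reactants: 17 the lactone aldehyde
Product: 18 (4S,5R)-4-[(tert-butyldimethylsilyl)oxy]-5-(2-methylprop-1-en-1-yl)oxolan-2-one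
Conditions: isopropyltriphenylphosphonium iodide, n-BuLi, THF, 0 °C; then 17, −78 to 0 °C
Reagents that add atoms: isopropyltriphenylphosphonium iodide, CC(C)[P+](c1ccccc1)(c1ccccc1)c1ccccc1.[I-]
Why: Wittig olefination with the unstabilised isopropylidene ylide, which should add to the aldehyde far faster than to the lactone carbonyl at −78 °C and creates no new stereo-element because the new alkene carbon carries two methyl groups.

Step 13
Reactants: 18 the isobutenyl lactone; 19 3-[(tert-butyldimethylsilyl)oxy]propanal
Product: 21 (4S,5R)-4-[(tert-butyldimethylsilyl)oxy]-3-{1-hydroxy-3-[(tert-butyldimethylsilyl)oxy]propyl}-5-(2-methylprop-1-en-1-yl)oxolan-2-one (3,4-trans expected; carbinol epimers), via lithium enolate 20 (not isolated)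
Conditions: LiN(i-Pr)2 (1.1 equiv), THF, −78 °C; then 19, −78 °C; AcOH quench at −78 °C
Reagents that add atoms: none
Why: Aldol addition of the lithium lactone enolate 20, which at −78 °C should add to the aldehyde faster than it expels the β-silyloxy group, the electrophile entering anti to that group (this centre and the new carbinol centre are both erased in step 14).

Step 14
Reactants: 21 the aldol adduct
Product: 23 (3E,4S,5R)-4-[(tert-butyldimethylsilyl)oxy]-3-{3-[(tert-butyldimethylsilyl)oxy]propylidene}-5-(2-methylprop-1-en-1-yl)oxolan-2-one, via secondary mesylate 22 (not isolated)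
Conditions: MsCl, Et3N, CH2Cl2, 0 °C; then DBU, 0 °C to rt
Reagents that add atoms: none
Why: Mesylation followed by base-induced E1cB elimination through the lactone enolate should give mainly the (E)-alkylidene lactone, the thermodynamically preferred geometry in which the chain avoids the carbonyl oxygen, and the minor (Z)-isomer is removed by chromatography.

Step 15
Reactants: 23 the bis-silyl alkylidene lactone
Product: 24 (3E,4S,5R)-4-[(tert-butyldimethylsilyl)oxy]-3-(3-hydroxypropylidene)-5-(2-methylprop-1-en-1-yl)oxolan-2-one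
Conditions: camphorsulfonic acid (10 mol %), MeOH/CH2Cl2 (1:1), 0 °C
Reagents that add atoms: none
Why: Acid-catalysed methanolysis should discriminate the unhindered primary silyl ether from the secondary allylic one flanked by the ring substituents.

Step 16
Reactants: 24 the homoallylic alcohol
Product: 25 (3E)-3-[(4S,5R)-4-[(tert-butyldimethylsilyl)oxy]-5-(2-methylprop-1-en-1-yl)-2-oxooxolan-3-ylidene]propanal
Conditions: Dess–Martin periodinane, NaHCO3, CH2Cl2, 0 °C; used directly in step 17
Reagents that add atoms: none
Why: Buffered Dess–Martin oxidation gives the β,γ-unsaturated aldehyde under neutral conditions that should neither move the double bond nor enolise the doubly activated CH2.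

Step 17
Reactants: 25 the lactone aldehyde; 12 (2Z,6E)-7-iodo-3-methylocta-2,6-dien-1-yl benzoate (1.5 equiv)
Product: 27 (2Z,6E,8R,10E)-10-[(4S,5R)-4-[(tert-butyldimethylsilyl)oxy]-5-(2-methylprop-1-en-1-yl)-2-oxooxolan-3-ylidene]-8-hydroxy-3,7-dimethyldeca-2,6-dien-1-yl benzoate, via zirconocene alkoxide 26 (not isolated)
Conditions: CrCl2 (15 mol %), (S)-N-[2-(4-isopropyl-4,5-dihydro-1,3-oxazol-2-yl)-6-methylphenyl]methanesulfonamide (17 mol %), 1,8-bis(dimethylamino)naphthalene (17 mol %), NiCl2(2,9-dimethyl-1,10-phenanthroline) (2 mol %), Mn powder (2 equiv), Cp2ZrCl2 (1.2 equiv), LiCl (2 equiv), MeCN, rt; aqueous work-up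
Reagents that add atoms: none
Why: Zerovalent nickel inserts into the C–I bond of 12 with retention of the (E)-geometry, the alkenyl group passes to trivalent chromium carrying the chiral sulfonamide ligand, and this weakly basic alkenylchromium adds to the aldehyde carbon of 25, after which Cp2ZrCl2 takes over the alkoxide (26) and Mn returns chromium to the divalent state. The closest known reaction type is the catalytic asymmetric Nozaki–Hiyama–Kishi alkenylation of an aldehyde. No ring is closed. The new C8 centre is set by the ligand alone, because the ring stereocentres are too remote to bias the aldehyde faces; Si-face attack gives (8R), for which the (S)-ligand is proposed, with the antipode taken instead if a trial on a simple aldehyde shows the opposite sense. The step needs selectivity for the aldehyde over the lactone, the benzoate and the enoate acceptor and must not enolise the activated CH2 of 25; the carbonyl selectivity and low basicity of organochromium reagents should secure both, and a low nickel loading keeps the allylic benzoate from ionising. The (E)-alkylidene geometry keeps the new alkoxide away from the lactone carbonyl, so no translactonisation can follow.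

Step 18
Reactants: 27 the silyl-protected allylic alcohol
Product: 28 (2Z,6E,8R,10E)-8-hydroxy-10-[(4S,5R)-4-hydroxy-5-(2-methylprop-1-en-1-yl)-2-oxooxolan-3-ylidene]-3,7-dimethyldeca-2,6-dien-1-yl benzoate
Conditions: HF·pyridine, THF, 0 °C to rt
Reagents that add atoms: none
Why: Fluoride-mediated cleavage of the secondary silyl ether under mildly acidic, non-basic conditions that should spare the benzoate, the lactone and the allylic alcohol.

Step 19
Reactants: 28 the diol
Product: 29 the target, (2Z,6E,8R,10E)-8-acetoxy-10-[(4S,5R)-4-acetoxy-5-(2-methylprop-1-en-1-yl)-2-oxooxolan-3-ylidene]-3,7-dimethyldeca-2,6-dien-1-yl benzoate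
Conditions: Ac2O, pyridine, DMAP (cat.), CH2Cl2, 0 °C to rt
Reagents that add atoms: acetic anhydride, CC(=O)OC(C)=O
Why: Pyridine/DMAP-promoted acetylation esterifies both secondary hydroxyls (ring C4' and chain C8) in one operation without touching any stereocentre.

**Compound list**

1 | pent-3-yn-1-ol | CC#CCCO | starting material
2 | 5-iodopent-2-yne | CC#CCCI | intermediate
3 | but-2-yn-1-ol | CC#CCO | starting material
4 | sodium 2,2-bis(2-methoxyethoxy)-3-methyl-2,5-dihydro-1,2-oxaaluminol-2-uide (cyclic alkenylalanate) | CC1=CCO[Al-]1(OCCOC)OCCOC.[Na+] | intermediate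
5 | (Z)-3-iodobut-2-en-1-ol | C/C(I)=C/CO | intermediate
6 | (Z)-tert-butyl[(3-iodobut-2-en-1-yl)oxy]dimethylsilane | C/C(I)=C/CO[Si](C)(C)C(C)(C)C | intermediate
7 | pent-3-yn-1-ylzinc iodide | CC#CCC[Zn]I | intermediate
8 | (Z)-tert-butyldimethyl[(3-methyloct-2-en-6-yn-1-yl)oxy]silane | CC#CCC/C(C)=C\CO[Si](C)(C)C(C)(C)C | intermediate
9 | chlorobis(cyclopentadienyl){(2E,6Z)-8-[(tert-butyldimethylsilyl)oxy]-6-methylocta-2,6-dien-2-yl}zirconium | C/C([Zr](Cl)(C1C=CC=C1)C1C=CC=C1)=C\CC/C(C)=C\CO[Si](C)(C)C(C)(C)C | intermediate
10 | tert-butyl{[(2Z,6E)-7-iodo-3-methylocta-2,6-dien-1-yl]oxy}dimethylsilane | C/C(I)=C\CC/C(C)=C\CO[Si](C)(C)C(C)(C)C | intermediate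
11 | (2Z,6E)-7-iodo-3-methylocta-2,6-dien-1-ol | C/C(I)=C\CC/C(C)=C\CO | intermediate
12 | (2Z,6E)-7-iodo-3-methylocta-2,6-dien-1-yl benzoate | C/C(I)=C\CC/C(C)=C\COC(=O)c1ccccc1 | intermediate
13 | 2-deoxy-D-ribose (open-chain form) | O=CC[C@H](O)[C@H](O)CO | starting material
14 | 2-deoxy-D-ribono-1,4-lactone | C1C(=O)O[C@H](CO)[C@H]1O | intermediate
15 | (4S,5R)-4-(TBSO)-5-[(TBSO)methyl]oxolan-2-one | C1C(=O)O[C@H](CO[Si](C)(C)C(C)(C)C)[C@H]1O[Si](C)(C)C(C)(C)C | intermediate
16 | (4S,5R)-4-(TBSO)-5-(hydroxymethyl)oxolan-2-one | C1C(=O)O[C@H](CO)[C@H]1O[Si](C)(C)C(C)(C)C | intermediate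
17 | (2S,3S)-3-(TBSO)-5-oxooxolane-2-carbaldehyde | C1C(=O)O[C@H](C=O)[C@H]1O[Si](C)(C)C(C)(C)C | intermediate
18 | (4S,5R)-4-(TBSO)-5-(2-methylprop-1-en-1-yl)oxolan-2-one | C1C(=O)O[C@H](C=C(C)C)[C@H]1O[Si](C)(C)C(C)(C)C | intermediate
19 | 3-[(tert-butyldimethylsilyl)oxy]propanal | O=CCCO[Si](C)(C)C(C)(C)C | starting material
20 | lithium enolate of 18 | C1=C(O[Li])O[C@H](C=C(C)C)[C@H]1O[Si](C)(C)C(C)(C)C | intermediate
21 | aldol adduct of 18 and 19 (3,4-trans; carbinol epimers) | [C@@H]1(C(O)CCO[Si](C)(C)C(C)(C)C)C(=O)O[C@H](C=C(C)C)[C@H]1O[Si](C)(C)C(C)(C)C | intermediate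
22 | methanesulfonate of 21 | [C@@H]1(C(OS(C)(=O)=O)CCO[Si](C)(C)C(C)(C)C)C(=O)O[C@H](C=C(C)C)[C@H]1O[Si](C)(C)C(C)(C)C | intermediate
23 | (3E,4S,5R)-4-(TBSO)-3-[3-(TBSO)propylidene]-5-(2-methylprop-1-en-1-yl)oxolan-2-one | CC(C)(C)[Si](C)(C)OCC/C=C1/C(=O)O[C@H](C=C(C)C)[C@H]1O[Si](C)(C)C(C)(C)C | intermediate
24 | (3E,4S,5R)-4-(TBSO)-3-(3-hydroxypropylidene)-5-(2-methylprop-1-en-1-yl)oxolan-2-one | OCC/C=C1/C(=O)O[C@H](C=C(C)C)[C@H]1O[Si](C)(C)C(C)(C)C | intermediate
25 | (3E)-3-[(4S,5R)-4-(TBSO)-5-(2-methylprop-1-en-1-yl)-2-oxooxolan-3-ylidene]propanal | O=CC/C=C1/C(=O)O[C@H](C=C(C)C)[C@H]1O[Si](C)(C)C(C)(C)C | intermediate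
26 | chlorobis(cyclopentadienyl)zirconium alkoxide of 27 | Cl[Zr](C2C=CC=C2)(C3C=CC=C3)O[C@H](C/C=C1/C(=O)O[C@H](C=C(C)C)[C@H]1O[Si](C)(C)C(C)(C)C)/C(C)=C/CC/C(C)=C\COC(=O)c1ccccc1 | intermediate
27 | (8R)-allylic alcohol, ring OTBS, chain benzoate (name as in step 17) | O[C@H](C/C=C1/C(=O)O[C@H](C=C(C)C)[C@H]1O[Si](C)(C)C(C)(C)C)/C(C)=C/CC/C(C)=C\COC(=O)c1ccccc1 | intermediate
28 | (8R,4'S)-diol (name as in step 18) | O[C@H](C/C=C1/C(=O)O[C@H](C=C(C)C)[C@H]1O)/C(C)=C/CC/C(C)=C\COC(=O)c1ccccc1 | intermediate
29 | CNP0262857.1 (name as in step 19) | CC(=O)O[C@H](C/C=C1/C(=O)O[C@H](C=C(C)C)[C@H]1OC(C)=O)/C(C)=C/CC/C(C)=C\COC(=O)c1ccccc1 | target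

**Count and risks**

Total steps: 19. Longest linear sequence: 12 steps (13 to 29, steps 8–19).

1. Step 17. The ligand-controlled addition may show poor facial selectivity, since no stereocentre of 25 lies near the aldehyde. A slow coupling would also give the β,γ-unsaturated aldehyde time to enolise and lose the ring silyloxy group. Fallback (sets out from 25 and 12, comes back at 27): 25 and 12 are coupled without chiral ligand (CrCl2 4 equiv, NiCl2 1 mol %, DMSO/THF, rt), which should give 27 mixed with its C8 epimer, the (8S)-alcohol F1. The mixture is oxidised (Dess–Martin periodinane, NaHCO3, CH2Cl2, 0 °C) to the single 8-oxo enone F2. F2 is reduced with (S)-2-methyl-CBS-oxazaborolidine (20 mol %) and catecholborane (toluene, −78 °C; Corey–Bakshi–Shibata reduction with the α-methyl alkenyl group as the large substituent), which should return the (8R)-alcohol 27.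

2. Step 14. The elimination may give poor control of the exocyclic alkene geometry, and the amidine base may move the new double bond into the ring. Fallback (sets out from 18, comes back at 23): the lithium enolate of 18 (LiN(i-Pr)2, THF, −78 °C) is brominated with N-bromosuccinimide to the α-bromo lactone F3. Bromide is displaced with PPh3 (MeCN, 60 °C) to give the phosphonium bromide F4, which is deprotonated (Et3N, CH2Cl2) to the stabilised ring phosphorane F5. A Wittig reaction of F5 with 19 (toluene, 80 °C) should give 23, because stabilised α-phosphoranylidene lactones are known to give (E)-alkylidene lactones; the geometry is then set by the olefination and not by an elimination.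

3. Step 12. The basic ylide may epimerise the α-oxygenated aldehyde, expel the β-silyloxy group or attack the lactone carbonyl. Fallback (sets out from 17, comes back at 18): non-basic Takai–Lombardo methylenation of 17 (Zn, CH2Br2, TiCl4, THF/CH2Cl2, 0 °C) gives the 5-vinyl lactone F6. Cross-metathesis of F6 with 2-methylbut-2-ene as solvent (second-generation Grubbs catalyst, (H2IMes)(PCy3)Cl2Ru=CHPh, 5 mol %, 40 °C) should exchange the terminal CH2 for CMe2 and give 18.

**Further compounds**

F1 | step 17 | C8 epimer of 27, the (8S)-alcohol | O[C@@H](C/C=C1/C(=O)O[C@H](C=C(C)C)[C@H]1O[Si](C)(C)C(C)(C)C)/C(C)=C/CC/C(C)=C\COC(=O)c1ccccc1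
F2 | step 17 | 8-oxo enone corresponding to 27 | O=C(C/C=C1/C(=O)O[C@H](C=C(C)C)[C@H]1O[Si](C)(C)C(C)(C)C)/C(C)=C/CC/C(C)=C\COC(=O)c1ccccc1
F3 | step 14 | 3-bromo derivative of 18 (C3 epimers; ring centres as in 18) | BrC1C(=O)O[C@H](C=C(C)C)[C@H]1O[Si](C)(C)C(C)(C)C
F4 | step 14 | triphenylphosphonium bromide at C3 of 18 (ring centres as in 18) | [Br-].c1ccccc1[P+](c1ccccc1)(c1ccccc1)C1C(=O)O[C@H](C=C(C)C)[C@H]1O[Si](C)(C)C(C)(C)C
F5 | step 14 | 3-(triphenylphosphoranylidene) derivative of 18 (ring centres as in 18) | c1ccccc1P(c1ccccc1)(c1ccccc1)=C1C(=O)O[C@H](C=C(C)C)[C@H]1O[Si](C)(C)C(C)(C)C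
F6 | step 12 | (4S,5R)-4-[(tert-butyldimethylsilyl)oxy]-5-ethenyloxolan-2-one | C1C(=O)O[C@H](C=C)[C@H]1O[Si](C)(C)C(C)(C)C
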